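**Plan**

- Numbering of the target: lactone O1, C2 (C=O), C3 (bears the carbinol C1′), C4 (Br), C5, exocyclic C6 (Br2).
- Retrosynthesis: remove the silyl ether; cut O1–C5 together with one C6–Br bond (bromolactonisation); then C6–Br back to C6–Si, C4–C5 (Sonogashira), C3=C4 (Ramirez olefination of an α-keto ester) and C3–C1′ (Morita–Baylis–Hillman).
- Forward: the chain is joined C1′–C3, then C3=C4, then C4–C5; the only ring, the furanone, closes in step 9.
- Enabling feature: the O1–C5 enol ester with its C6Br2 terminus is the adduct of a carboxylate oxygen and Br+ across a C5≡C6–Br alkyne. That alkyne sits cis to the C2 carboxyl on the C3=C4 double bond.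
- Stereochemistry: C1′ (R) is set in the β-isocupreidine-catalysed Baylis–Hillman step and is a spectator afterwards; the C3=C4 geometry comes from coupling at the bromine trans to the silyloxybutyl arm.

Key step: step 9

Assumption: β-isocupreidine with the hexafluoroisopropyl acrylate is taken to give the (R)-adduct with butanal, as it does with other aliphatic aldehydes.

**Route**

Step 1
Reactants: 1 butanal; 2 1,1,1,3,3,3-hexafluoropropan-2-yl acrylate
Product: 3 1,1,1,3,3,3-hexafluoropropan-2-yl (R)-3-hydroxy-2-methylenehexanoate
Conditions: β-isocupreidine (10 mol %), DMF, −55 °C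
Reagents that add atoms: none
Why: Asymmetric Morita–Baylis–Hillman reaction in which the cinchona-derived amine adds to the activated acrylate, the enolate attacks butanal, and the catalyst's phenolic OH hydrogen-bonds the aldolate so that only the betaine leading to the (R)-carbinol eliminates the amine, which sets C1′.

Step 2
Reactants: 3 1,1,1,3,3,3-hexafluoropropan-2-yl (R)-3-hydroxy-2-methylenehexanoate
Product: 4 methyl (R)-3-hydroxy-2-methylenehexanoate
Conditions: MeOH, Et3N (cat.), rt
Reagents that add atoms: methanol, CO
Why: Base-catalysed transesterification of an activated fluoroalkyl ester, whose good leaving group allows exchange at room temperature without touching C1′ and gives an ester that tolerates the ozone, ylide and coupling steps ahead.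

Step 3
Reactants: 4 methyl (R)-3-hydroxy-2-methylenehexanoate
Product: 5 methyl (R)-3-(tert-butyldimethylsilyloxy)-2-methylenehexanoate
Conditions: TBSCl, imidazole, DMF, rt
Reagents that add atoms: tert-butyldimethylsilyl chloride, CC(C)(C)[Si](C)(C)Cl
Why: Standard silyl ether formation on a secondary alcohol, needed so that the keto ester of the next step cannot enolise to a reductone or undergo retro-aldol cleavage.

Step 4
Reactants: 5 methyl (R)-3-(tert-butyldimethylsilyloxy)-2-methylenehexanoate
Product: 7 methyl (R)-3-(tert-butyldimethylsilyloxy)-2-oxohexanoate, via secondary ozonide 6 (not isolated)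
Conditions: O3, CH2Cl2, −78 °C; then Me2S, −78 °C → rt
Reagents that add atoms: ozone, [O-][O+]=O
Why: Ozonolysis with reductive work-up cleaves the only C=C bond to the α-keto ester under neutral conditions, which leave the silyl ether, the ester and the enolisable C1′ centre next to the new ketone intact.

Step 5
Reactants: 7 methyl (R)-3-(tert-butyldimethylsilyloxy)-2-oxohexanoate; 8 carbon tetrabromide
Product: 9 methyl (R)-3,3-dibromo-2-[1-(tert-butyldimethylsilyloxy)butyl]acrylate
Conditions: PPh3 (4 equiv), CH2Cl2, 0 °C → rt
Reagents that add atoms: none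
Why: Ramirez dibromo-olefination (first stage of the Corey–Fuchs sequence), which works on ketones when they are activated by an adjacent ester, as here, and uses no base that could epimerise C1′.

Step 6
Reactants: 9 methyl (R)-3,3-dibromo-2-[1-(tert-butyldimethylsilyloxy)butyl]acrylate; 10 ethynyltrimethylsilane
Product: 11 methyl (R,E)-3-bromo-2-[1-(tert-butyldimethylsilyloxy)butyl]-5-(trimethylsilyl)pent-2-en-4-ynoate
Conditions: PdCl2(PPh3)2 (5 mol %), CuI (10 mol %), i-Pr2NEt, THF, rt; 1.05 equiv of the alkyne added slowly
Reagents that add atoms: none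
Why: Sonogashira mono-alkynylation of a 1,1-dibromoalkene, in which oxidative addition should prefer the C–Br bond trans to the bulky silyloxybutyl arm (cis to the flat ester) and stop after one coupling because the gem-dibromide is more reactive than the bromoenyne, which places alkyne and ester cis on C3=C4.

Step 7
Reactants: 11 methyl (R,E)-3-bromo-2-[1-(tert-butyldimethylsilyloxy)butyl]-5-(trimethylsilyl)pent-2-en-4-ynoate
Product: 12 methyl (R,E)-3,5-dibromo-2-[1-(tert-butyldimethylsilyloxy)butyl]pent-2-en-4-ynoate
Conditions: NBS, AgNO3 (10 mol %), acetone, rt, dark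
Reagents that add atoms: N-bromosuccinimide, BrN1C(=O)CCC1=O
Why: Silver-catalysed bromodesilylation of an alkynylsilane, in which Ag(I) turns the C(sp)–Si bond into a silver acetylide that NBS brominates, while the vinyl bromide, the electron-poor alkene and the silyl ether are inert.

Step 8
Reactants: 12 methyl (R,E)-3,5-dibromo-2-[1-(tert-butyldimethylsilyloxy)butyl]pent-2-en-4-ynoate
Product: 14 (R,E)-3,5-dibromo-2-[1-(tert-butyldimethylsilyloxy)butyl]pent-2-en-4-ynoic acid, via trimethylstannyl ester 13 (not isolated)
Conditions: Me3SnOH, ClCH2CH2Cl, 70 °C; then 1 M HCl (work-up)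
Reagents that add atoms: trimethyltin hydroxide, C[Sn](C)(C)O
Why: Trimethyltin hydroxide ester hydrolysis, in which tin activates the carbonyl and delivers its own hydroxide under near-neutral conditions, sparing the silyl ether and avoiding free hydroxide that could displace the β-bromine by addition–elimination or attack the bromoalkyne.

Step 9
Reactants: 14 (R,E)-3,5-dibromo-2-[1-(tert-butyldimethylsilyloxy)butyl]pent-2-en-4-ynoic acid
Product: 15 (R)-4-bromo-3-[1-(tert-butyldimethylsilyloxy)butyl]-5-(dibromomethylene)furan-2(5H)-one
Conditions: NBS (1.1 equiv), NaHCO3, MeCN, 0 °C → rt, dark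
Reagents that add atoms: N-bromosuccinimide, BrN1C(=O)CCC1=O
Why: Electrophilic bromolactonisation, in which NBS transfers Br+ to the C5≡C6 bromoalkyne and the carboxylate oxygen opens the bromirenium ion at C5, forming O1–C5 and the second C6–Br bond. The closest known reactions are the halolactonisations of (Z)-2-en-4-ynoic acids to 5-(halomethylene)furan-2(5H)-ones and of 1-haloalkynoic acids to dihalomethylene enol lactones. The single ring closes in the 5-exo-dig mode. No stereocentre is formed, since the C6Br2 terminus is symmetrical and C1′ is a spectator. The step needs 5-exo closure (O to C5) over 6-endo closure (O to C6), and this is secured by the polarisation of a 1-bromoalkyne, which sends nucleophiles to the carbon remote from bromine (the same bias that makes 1-haloalkynes hydrate to α-halomethyl ketones), together with the cis placement of carboxyl and alkynyl fixed in step 6. The tetrasubstituted, electron-poor C3=C4 bond and the silyl ether do not compete for Br+ under bicarbonate buffering.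

Step 10
Reactants: 15 (R)-4-bromo-3-[1-(tert-butyldimethylsilyloxy)butyl]-5-(dibromomethylene)furan-2(5H)-one
Product: 16 (R)-4-bromo-5-(dibromomethylene)-3-(1-hydroxybutyl)furan-2(5H)-one
Conditions: 48% aq. HF, MeCN, 0 °C → rt
Reagents that add atoms: none
Why: Acidic fluoride desilylation of a secondary TBS ether, chosen over basic fluoride because the brominated enol lactone is acid-stable but would be attacked by base or nucleophiles.

**Compound list**

1 | butanal | CCCC=O | starting material
2 | 1,1,1,3,3,3-hexafluoropropan-2-yl acrylate | C=CC(=O)OC(C(F)(F)F)C(F)(F)F | starting material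
3 | 1,1,1,3,3,3-hexafluoropropan-2-yl (R)-3-hydroxy-2-methylenehexanoate | CCC[C@@H](O)C(=C)C(=O)OC(C(F)(F)F)C(F)(F)F | intermediate
4 | methyl (R)-3-hydroxy-2-methylenehexanoate | CCC[C@@H](O)C(=C)C(=O)OC | intermediate
5 | methyl (R)-3-(tert-butyldimethylsilyloxy)-2-methylenehexanoate | CCC[C@@H](O[Si](C)(C)C(C)(C)C)C(=C)C(=O)OC | intermediate
6 | methyl 3-[(R)-1-(tert-butyldimethylsilyloxy)butyl]-1,2,4-trioxolane-3-carboxylate (secondary ozonide, both ring epimers) | CCC[C@@H](O[Si](C)(C)C(C)(C)C)C1(C(=O)OC)OCOO1 | intermediate
7 | methyl (R)-3-(tert-butyldimethylsilyloxy)-2-oxohexanoate | CCC[C@@H](O[Si](C)(C)C(C)(C)C)C(=O)C(=O)OC | intermediate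
8 | carbon tetrabromide | BrC(Br)(Br)Br | starting material
9 | methyl (R)-3,3-dibromo-2-[1-(tert-butyldimethylsilyloxy)butyl]acrylate | CCC[C@@H](O[Si](C)(C)C(C)(C)C)C(C(=O)OC)=C(Br)Br | intermediate
10 | ethynyltrimethylsilane | C#C[Si](C)(C)C | starting material
11 | methyl (R,E)-3-bromo-2-[1-(tert-butyldimethylsilyloxy)butyl]-5-(trimethylsilyl)pent-2-en-4-ynoate (ester cis to alkyne) | CCC[C@@H](O[Si](C)(C)C(C)(C)C)/C(C(=O)OC)=C(\Br)C#C[Si](C)(C)C | intermediate
12 | methyl (R,E)-3,5-dibromo-2-[1-(tert-butyldimethylsilyloxy)butyl]pent-2-en-4-ynoate | CCC[C@@H](O[Si](C)(C)C(C)(C)C)/C(C(=O)OC)=C(\Br)C#CBr | intermediate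
13 | trimethylstannyl (R,E)-3,5-dibromo-2-[1-(tert-butyldimethylsilyloxy)butyl]pent-2-en-4-ynoate | CCC[C@@H](O[Si](C)(C)C(C)(C)C)/C(C(=O)O[Sn](C)(C)C)=C(\Br)C#CBr | intermediate
14 | (R,E)-3,5-dibromo-2-[1-(tert-butyldimethylsilyloxy)butyl]pent-2-en-4-ynoic acid (acid cis to alkyne) | CCC[C@@H](O[Si](C)(C)C(C)(C)C)/C(C(O)=O)=C(\Br)C#CBr | intermediate
15 | (R)-4-bromo-3-[1-(tert-butyldimethylsilyloxy)butyl]-5-(dibromomethylene)furan-2(5H)-one | CCC[C@@H](O[Si](C)(C)C(C)(C)C)C1=C(Br)C(=C(Br)Br)OC1=O | intermediate
16 | (R)-4-bromo-5-(dibromomethylene)-3-(1-hydroxybutyl)furan-2(5H)-one | CCC[C@@H](O)C1=C(Br)C(=C(Br)Br)OC1=O | target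

**Step count**

Total steps: 10. Longest linear sequence: 10 steps (fully linear from butanal; 8 and 10 are commercial).

**Steps most likely to fail**

Step 6. Oxidative addition may not discriminate well between the two C–Br bonds, or a second alkynylation may follow the first; no close precedent for this tetrasubstituted dibromoacrylate is claimed, so this is the least certain step. A wrongly coupled isomer cannot lactonise in step 9 and would be purged there, but material would be lost. The fallback replaces steric control by chelation control and makes the alkene carbon the nucleophile. Setting out from dibromide 9, i-PrMgCl·LiCl in THF at −78 °C should exchange the bromine syn to the ester, whose carbonyl chelates magnesium, to give the alkenylmagnesium chloride F1. Quenching with iodine should give methyl (R,Z)-3-bromo-3-iodo-2-[1-(tert-butyldimethylsilyloxy)butyl]acrylate F2. A Sonogashira coupling of this with 10 at the much more reactive C–I bond comes back to the route at 11.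

Step 9. Closure may go partly 6-endo onto C6, or the carboxylate may add to the bromoalkyne without bromine transfer. The fallback separates ring closure from bromination. Setting out from acid 14, catalytic AgNO3 in acetone should give the strictly 5-exo cycloisomerisation product (R,Z)-4-bromo-5-(bromomethylene)-3-[1-(tert-butyldimethylsilyloxy)butyl]furan-2(5H)-one F3. Bromine in CH2Cl2 should add across the exocyclic enol double bond to give the tetrabromide 4,5-dibromo-5-(dibromomethyl)-3-[(R)-1-(tert-butyldimethylsilyloxy)butyl]furan-2(5H)-one F4. Triethylamine should then eliminate HBr and return to the route at 15.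

Step 8. Acyl substitution at the hindered ester may be slow, letting attack at the β-bromo carbon or at the bromoalkyne compete on prolonged heating. The fallback is a redox detour without any acyl substitution. Setting out from ester 12, DIBAL-H in CH2Cl2 at −78 °C should give the allylic alcohol (R,Z)-3,5-dibromo-2-[1-(tert-butyldimethylsilyloxy)butyl]pent-2-en-4-yn-1-ol F5. Dess–Martin oxidation should give the enal (R,E)-3,5-dibromo-2-[1-(tert-butyldimethylsilyloxy)butyl]pent-2-en-4-ynal F6. Pinnick oxidation (NaClO2, NaH2PO4, 2-methyl-2-butene, t-BuOH/H2O) then comes back to the route at 14.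

**Further compounds**

F1 | step 6 | chloromagnesium alkenyl reagent, methyl (R)-3-bromo-3-(chloromagnesio)-2-[1-(tert-butyldimethylsilyloxy)butyl]acrylate (Mg cis to ester) | CCC[C@@H](O[Si](C)(C)C(C)(C)C)/C(C(=O)OC)=C(\Br)[Mg]Cl
F2 | step 6 | methyl (R,Z)-3-bromo-3-iodo-2-[1-(tert-butyldimethylsilyloxy)butyl]acrylate | CCC[C@@H](O[Si](C)(C)C(C)(C)C)/C(C(=O)OC)=C(\Br)I
F3 | step 9 | (R,Z)-4-bromo-5-(bromomethylene)-3-[1-(tert-butyldimethylsilyloxy)butyl]furan-2(5H)-one | CCC[C@@H](O[Si](C)(C)C(C)(C)C)C1=C(Br)C(=C/Br)/OC1=O
F4 | step 9 | 4,5-dibromo-5-(dibromomethyl)-3-[(R)-1-(tert-butyldimethylsilyloxy)butyl]furan-2(5H)-one (C5 epimers) | CCC[C@@H](O[Si](C)(C)C(C)(C)C)C1=C(Br)C(Br)(C(Br)Br)OC1=O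
F5 | step 8 | (R,Z)-3,5-dibromo-2-[1-(tert-butyldimethylsilyloxy)butyl]pent-2-en-4-yn-1-ol | CCC[C@@H](O[Si](C)(C)C(C)(C)C)/C(CO)=C(\Br)C#CBr
F6 | step 8 | (R,E)-3,5-dibromo-2-[1-(tert-butyldimethylsilyloxy)butyl]pent-2-en-4-ynal | CCC[C@@H](O[Si](C)(C)C(C)(C)C)/C(C=O)=C(\Br)C#CBr
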